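**Plan**

1. Carotenoid numbering is used: the ring is C2–C3–C4–C5–C6, C1 is the CMe2OH carbon on C2, and C7 is the first polyene carbon on C6. The three carbon substituents on the ring (polyene, CMe2OH, 5‑CH3) are all cis and the 5‑OH is trans to them.
2. Retrosynthetic cuts, in order: C7=C8 (ring C10 sulfone + C30 polyenal, the latter cut at C7'=C8' into crocetindialdehyde and a geranyl ylide); the two methyls on C1 and the C5–O bond; then both bonds to the ring's only unsubstituted pair C3H2–C4H2 (C2–C3 and C4–C5) at once.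
3. Enabling feature: that ethano pair lies between C2, whose C1 carbinol is an ester in disguise (so C2 can be a malonate carbanion), and C5, a methyl carbinol that is a methyl ketone in disguise. This 1,3‑donor/acceptor pair across C6 is matched by a vinylphosphonium salt (acceptor carbon C3, ylide carbon C4).
4. Forward order: acyclic C6 stereocenter, then the cyclopentene ring by the annulation, then a temporary cis‑fused γ‑lactone ring between O–C7 and C1 (not in the target, cleaved by MeMgBr), then the chain.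
5. Stereochemistry: C6 from iridium‑catalysed allylic alkylation; C2 from the cis‑fused lactone (decarboxylation and protonation); C5 from convex‑face hydration of the bicycle; double bonds from E building blocks plus iodine equilibration.

Key step: step 5

Assumption: ligand L in step 3 is the antipode of O,O'‑(1,1'‑binaphthalene‑2,2'‑diyl) N,N‑bis(1‑phenylethyl)phosphoramidite that gives (S)‑5; the mirror‑image ligand is taken if the sense of induction proves opposite.
Assumption: (E)‑but‑2‑ene‑1,4‑diol, geranyl bromide and all‑E crocetindialdehyde are taken as purchasable.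

**Route**

Step 1
Reactants: 1 (E)-but-2-ene-1,4-diol
Product: 2 (E)-4-[(tert-butyldiphenylsilyl)oxy]but-2-en-1-ol
Conditions: NaH (1.0 equiv), THF, 0 °C; then TBDPSCl (1.0 equiv), 0 °C → rt
Reagents that add atoms: tert-butyl(chloro)diphenylsilane, CC(C)(C)[Si](Cl)(c1ccccc1)c1ccccc1
Why: Williamson-type O-silylation of the monosodium alkoxide of a symmetrical diol should stop at the mono-ether; no stereocenter is formed.

Step 2
Reactants: 2 (E)-4-[(tert-butyldiphenylsilyl)oxy]but-2-en-1-ol
Product: 3 (E)-4-[(tert-butyldiphenylsilyl)oxy]but-2-en-1-yl methyl carbonate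
Conditions: ClCO2Me, pyridine, CH2Cl2, 0 °C
Reagents that add atoms: methyl chloroformate, COC(=O)Cl
Why: Acylation of the allylic alcohol with a chloroformate gives the carbonate leaving group needed for allylic substitution; no stereocenter is formed.

Step 3
Reactants: 3 (E)-4-[(tert-butyldiphenylsilyl)oxy]but-2-en-1-yl methyl carbonate; 4 dimethyl malonate
Product: 5 dimethyl 2-[(2S)-1-[(tert-butyldiphenylsilyl)oxy]but-3-en-2-yl]malonate
Conditions: [Ir(cod)Cl]2 (2 mol %), ligand L (4 mol %), 1,5,7-triazabicyclo[4.4.0]dec-5-ene (8 mol %), 4 (1.3 equiv), THF, rt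
Reagents that add atoms: none
Why: Iridium-catalysed asymmetric allylic alkylation of a linear (E)-allylic carbonate with a malonate is branched-selective, the chiral phosphoramidite–iridium allyl complex controlling the face of attack and so setting C6 (S), with the methoxide released from the carbonate serving as base.

Step 4
Reactants: 5 dimethyl 2-[(2S)-1-[(tert-butyldiphenylsilyl)oxy]but-3-en-2-yl]malonate
Product: 6 dimethyl 2-[(2S)-1-[(tert-butyldiphenylsilyl)oxy]-3-oxobutan-2-yl]malonate
Conditions: PdCl2(quinox) (5 mol %; quinox = 2-(4,5-dihydrooxazol-2-yl)quinoline), AgSbF6 (12 mol %), 70% aq. t-BuOOH, CH2Cl2, 0 °C → rt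
Reagents that add atoms: tert-butyl hydroperoxide, CC(C)(C)OO
Why: Wacker-type oxidation of the monosubstituted alkene with Markovnikov selectivity gives the methyl ketone (C5=O with the C18 methyl), and the acid-free peroxide variant is chosen so that C6, which is not a reacting atom but becomes α to the ketone, should keep its configuration.

Step 5
Reactants: 6 dimethyl 2-[(2S)-1-[(tert-butyldiphenylsilyl)oxy]-3-oxobutan-2-yl]malonate; 7 vinyltriphenylphosphonium bromide
Product: 10 dimethyl (2S)-2-{[(tert-butyldiphenylsilyl)oxy]methyl}-3-methylcyclopent-3-ene-1,1-dicarboxylate, via sodium malonate enolate 8 (not isolated), via phosphonium ylide 9 (not isolated)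
Conditions: NaH (1.0 equiv), THF, 0 °C; then 7 (1.1 equiv), THF/DMF, 0 °C → 45 °C
Reagents that add atoms: none
Why: The sodium malonate 8 adds to the CH2 terminus of the vinylphosphonium salt (forming C2–C3) to give the non-stabilised ylide 9, whose carbanionic C4 attacks the methyl ketone C5 in an intramolecular Wittig reaction (forming C4=C5 through an oxaphosphetane with loss of Ph3PO), so both bonds to the ethano unit arise in one flask operation. The closest known reaction type is the vinylphosphonium cyclopentene annulation of acetonylmalonates. The single ring closes in a 5-exo-trig mode, the ylide carbon attacking the exocyclic C=O. No new stereocenter is formed: C2 is deliberately a non-stereogenic gem-diester at this stage and the ring alkene is planar, while C6, set by the iridium catalyst in step 3, is carried through. The selectivity needed is deprotonation of the malonate C–H only, without enolising C6 or expelling the β-silyloxy group; it is secured by the large acidity gap, by one equivalent of NaH, by C2 being quaternary after the conjugate addition, and by the speed of five-membered ring closure. The position of the double bond (C4=C5) is fixed by the Wittig connectivity.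

Step 6
Reactants: 10 dimethyl (2S)-2-{[(tert-butyldiphenylsilyl)oxy]methyl}-3-methylcyclopent-3-ene-1,1-dicarboxylate
Product: 12 methyl (3aS,6aR)-4-methyl-1-oxo-3,3a,6,6a-tetrahydro-1H-cyclopenta[c]furan-6a-carboxylate, via hydroxy diester 11 (not isolated)
Conditions: Bu4NF, AcOH, THF, rt; then p-TsOH·H2O (cat.), toluene, 60 °C
Reagents that add atoms: none
Why: Fluoride desilylation followed by acid-promoted transesterification closes the γ-lactone between the C7 hydroxyl and the only ester it can reach, the one cis to it, which desymmetrises the gem-diester and makes C2 a stereocenter under the control of C6.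

Step 7
Reactants: 12 methyl (3aS,6aR)-4-methyl-1-oxo-3,3a,6,6a-tetrahydro-1H-cyclopenta[c]furan-6a-carboxylate
Product: 13 (3aR,6aR)-4-methyl-3,3a,6,6a-tetrahydro-1H-cyclopenta[c]furan-1-one
Conditions: LiCl, H2O (2 equiv), DMSO, 140 °C; dilute HCl work-up
Reagents that add atoms: none
Why: Krapcho dealkoxycarbonylation (chloride dealkylation of the methyl ester, then loss of CO2) gives a lactone enolate that can only be protonated to the cis-fused bicycle, so C2–H is set trans to C7 by the temporary lactone ring.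

Step 8
Reactants: 13 (3aR,6aR)-4-methyl-3,3a,6,6a-tetrahydro-1H-cyclopenta[c]furan-1-one
Product: 14 (3aS,4R,6aR)-4-hydroxy-4-methylhexahydro-1H-cyclopenta[c]furan-1-one
Conditions: Co(acac)2 (20 mol %), PhSiH3, O2 (1 atm), THF, rt; aq. Na2S2O3 work-up
Reagents that add atoms: dioxygen, O=O
Why: Mukaiyama hydration (hydrogen-atom transfer to C4, then capture of the tertiary C5 radical by O2) is Markovnikov-selective, and oxygen should enter on the convex face of the cis-fused bicycle, anti to the lactone ring, which sets C5 with OH trans and CH3 cis to C7.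

Step 9
Reactants: 14 (3aS,4R,6aR)-4-hydroxy-4-methylhexahydro-1H-cyclopenta[c]furan-1-one
Product: 15 (1R,2S,3R)-2-(hydroxymethyl)-3-(2-hydroxypropan-2-yl)-1-methylcyclopentan-1-ol
Conditions: MeMgBr (4 equiv), THF, −20 °C → rt; aq. NH4Cl
Reagents that add atoms: methylmagnesium bromide, C[Mg]Br
Why: Double Grignard addition to the lactone carbonyl builds the CMe2OH group at C1 and releases the C7 primary alcohol, cleaving the temporary ring; no stereocenter is touched, addition to the intermediate methyl ketone being faster than its enolisation at C2.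

Step 10
Reactants: 15 (1R,2S,3R)-2-(hydroxymethyl)-3-(2-hydroxypropan-2-yl)-1-methylcyclopentan-1-ol
Product: 16 (1R,2R,3R)-3-(2-hydroxypropan-2-yl)-1-methyl-2-{[(1-phenyl-1H-tetrazol-5-yl)sulfanyl]methyl}cyclopentan-1-ol
Conditions: 1-phenyl-1H-tetrazole-5-thiol, PPh3, DIAD, THF, 0 °C
Reagents that add atoms: 1-phenyl-1H-tetrazole-5-thiol, Sc1nnnn1-c1ccccc1
Why: Mitsunobu thioetherification activates only the primary alcohol, and the acidic thiol is a far better nucleophile than the neutral tertiary hydroxyls; C7 is not stereogenic.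

Step 11
Reactants: 16 (1R,2R,3R)-3-(2-hydroxypropan-2-yl)-1-methyl-2-{[(1-phenyl-1H-tetrazol-5-yl)sulfanyl]methyl}cyclopentan-1-ol
Product: 17 (1R,2R,3R)-3-(2-hydroxypropan-2-yl)-1-methyl-2-{[(1-phenyl-1H-tetrazol-5-yl)sulfonyl]methyl}cyclopentan-1-ol
Conditions: (NH4)6Mo7O24·4H2O (10 mol %), 30% H2O2, EtOH, 0 °C → rt
Reagents that add atoms: hydrogen peroxide, OO
Why: Molybdate-catalysed peroxide oxidation of the sulfide to the sulfone is the standard preparation of Julia–Kocienski reagents and leaves tertiary alcohols untouched.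

Step 12
Reactants: 17 (1R,2R,3R)-3-(2-hydroxypropan-2-yl)-1-methyl-2-{[(1-phenyl-1H-tetrazol-5-yl)sulfonyl]methyl}cyclopentan-1-ol
Product: 18 5-({(1R,2R,5R)-2-methyl-2-[(triethylsilyl)oxy]-5-{2-[(triethylsilyl)oxy]propan-2-yl}cyclopentyl}methylsulfonyl)-1-phenyl-1H-tetrazole
Conditions: Et3SiOTf, 2,6-lutidine, CH2Cl2, 0 °C → rt
Reagents that add atoms: triethylsilyl trifluoromethanesulfonate, CC[Si](CC)(CC)OS(=O)(=O)C(F)(F)F
Why: Silyl triflate silylation caps both tertiary alcohols so that no alkoxide can attack the tetrazole ring (Smiles-type ipso substitution) during the olefination.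

Step 13
Reactants: 19 geranyl bromide, (E)-1-bromo-3,7-dimethylocta-2,6-diene
Product: 20 geranyltriphenylphosphonium bromide
Conditions: PPh3, toluene, rt
Reagents that add atoms: triphenylphosphine, c1ccccc1P(c1ccccc1)c1ccccc1
Why: SN2 quaternisation of triphenylphosphine by the primary allylic bromide gives the Wittig salt with the (E)-trisubstituted alkene unchanged.

Step 14
Reactants: 20 geranyltriphenylphosphonium bromide; 21 crocetindialdehyde, (2E,4E,6E,8E,10E,12E,14E)-2,6,11,15-tetramethylhexadeca-2,4,6,8,10,12,14-heptaenedial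
Product: 23 apo-8'-lycopenal, (2E,4E,6E,8E,10E,12E,14E,16E,18E)-2,6,11,15,19,23-hexamethyltetracosa-2,4,6,8,10,12,14,16,18,22-decaenal, via geranylidene phosphorane 22 (not isolated)
Conditions: 21 (3 equiv), NaOMe, CH2Cl2/MeOH, 0 °C → rt; then I2 (cat.), CH2Cl2, rt, daylight; excess 21 recovered
Reagents that add atoms: none
Why: Wittig olefination of one aldehyde group of the symmetrical dialdehyde (used in excess) with the allylic ylide forms C7'=C8', and iodine-catalysed equilibration should bring the new disubstituted double bond to E.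

Step 15
Reactants: 18 bis(triethylsilyl) sulfone; 23 apo-8'-lycopenal
Product: 25 bis(triethylsilyl) ether of the target, via potassium sulfonyl carbanion 24 (not isolated)
Conditions: KN(SiMe3)2, THF, −78 °C; then 23, −78 °C → rt; then I2 (cat.), CH2Cl2, rt, daylight
Reagents that add atoms: none
Why: Julia–Kocienski olefination (carbanion addition to the aldehyde, Smiles rearrangement, loss of SO2 and tetrazolyl oxide) forms C7=C8 without ever placing a carbonyl next to C6, so the contra-thermodynamic all-cis ring should stay intact, and iodine equilibration should complete the E geometry.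

Step 16
Reactants: 25 bis(triethylsilyl) ether of the target
Product: 26 target, (1R,2R,3R)-3-(2-hydroxypropan-2-yl)-1-methyl-2-[(1E,3E,5E,7E,9E,11E,13E,15E,17E,19E)-3,7,12,16,20,24-hexamethylpentacosa-1,3,5,7,9,11,13,15,17,19,23-undecaen-1-yl]cyclopentan-1-ol
Conditions: Bu4NF, THF, rt → 40 °C, dark, argon
Reagents that add atoms: none
Why: Fluoride cleavage of the two tertiary triethylsilyl ethers is compatible with the polyene and should give the diol.

**Compound list**

1 | (E)-but-2-ene-1,4-diol | OC/C=C/CO | starting material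
2 | (E)-4-[(tert-butyldiphenylsilyl)oxy]but-2-en-1-ol | OC/C=C/CO[Si](c1ccccc1)(c1ccccc1)C(C)(C)C | intermediate
3 | (E)-4-[(tert-butyldiphenylsilyl)oxy]but-2-en-1-yl methyl carbonate | COC(=O)OC/C=C/CO[Si](c1ccccc1)(c1ccccc1)C(C)(C)C | intermediate
4 | dimethyl malonate | COC(=O)CC(=O)OC | starting material
5 | dimethyl 2-[(2S)-1-[(tert-butyldiphenylsilyl)oxy]but-3-en-2-yl]malonate | C=C[C@H](CO[Si](c1ccccc1)(c1ccccc1)C(C)(C)C)C(C(=O)OC)C(=O)OC | intermediate
6 | dimethyl 2-[(2S)-1-[(tert-butyldiphenylsilyl)oxy]-3-oxobutan-2-yl]malonate | CC(=O)[C@H](CO[Si](c1ccccc1)(c1ccccc1)C(C)(C)C)C(C(=O)OC)C(=O)OC | intermediate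
7 | vinyltriphenylphosphonium bromide | C=C[P+](c1ccccc1)(c1ccccc1)c1ccccc1.[Br-] | starting material
8 | sodium enolate of 6 (malonate carbon deprotonated) | CC(=O)[C@H](CO[Si](c1ccccc1)(c1ccccc1)C(C)(C)C)C(C(=O)OC)=C([O-])OC.[Na+] | intermediate (not isolated)
9 | dimethyl 2-[(2S)-1-[(tert-butyldiphenylsilyl)oxy]-3-oxobutan-2-yl]-2-[2-(triphenyl-λ5-phosphanylidene)ethyl]malonate | CC(=O)[C@H](CO[Si](c1ccccc1)(c1ccccc1)C(C)(C)C)C(CC=P(c1ccccc1)(c1ccccc1)c1ccccc1)(C(=O)OC)C(=O)OC | intermediate (not isolated)
10 | dimethyl (2S)-2-{[(tert-butyldiphenylsilyl)oxy]methyl}-3-methylcyclopent-3-ene-1,1-dicarboxylate | CC(C)(C)[Si](c1ccccc1)(c1ccccc1)OC[C@@H]1C(C(=O)OC)(C(=O)OC)CC=C1C | intermediate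
11 | dimethyl (2S)-2-(hydroxymethyl)-3-methylcyclopent-3-ene-1,1-dicarboxylate | OC[C@@H]1C(C(=O)OC)(C(=O)OC)CC=C1C | intermediate (not isolated)
12 | methyl (3aS,6aR)-4-methyl-1-oxo-3,3a,6,6a-tetrahydro-1H-cyclopenta[c]furan-6a-carboxylate (cis-fused) | O=C1OC[C@@H]2[C@@]1(C(=O)OC)CC=C2C | intermediate
13 | (3aR,6aR)-4-methyl-3,3a,6,6a-tetrahydro-1H-cyclopenta[c]furan-1-one (cis-fused) | O=C1OC[C@@H]2[C@H]1CC=C2C | intermediate
14 | (3aS,4R,6aR)-4-hydroxy-4-methylhexahydro-1H-cyclopenta[c]furan-1-one (OH cis to the ring-fusion hydrogens) | O=C1OC[C@@H]2[C@H]1CC[C@@]2(C)O | intermediate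
15 | (1R,2S,3R)-2-(hydroxymethyl)-3-(2-hydroxypropan-2-yl)-1-methylcyclopentan-1-ol | OC[C@@H]1[C@H](C(C)(C)O)CC[C@@]1(C)O | intermediate
16 | (1R,2R,3R)-3-(2-hydroxypropan-2-yl)-1-methyl-2-{[(1-phenyl-1H-tetrazol-5-yl)sulfanyl]methyl}cyclopentan-1-ol | c1ccccc1-n1nnnc1SC[C@@H]1[C@H](C(C)(C)O)CC[C@@]1(C)O | intermediate
17 | (1R,2R,3R)-3-(2-hydroxypropan-2-yl)-1-methyl-2-{[(1-phenyl-1H-tetrazol-5-yl)sulfonyl]methyl}cyclopentan-1-ol | O=S(=O)(C[C@@H]1[C@H](C(C)(C)O)CC[C@@]1(C)O)c1nnnn1-c1ccccc1 | intermediate
18 | 5-({(1R,2R,5R)-2-methyl-2-[(triethylsilyl)oxy]-5-{2-[(triethylsilyl)oxy]propan-2-yl}cyclopentyl}methylsulfonyl)-1-phenyl-1H-tetrazole | O=S(=O)(C[C@@H]1[C@H](C(C)(C)O[Si](CC)(CC)CC)CC[C@@]1(C)O[Si](CC)(CC)CC)c1nnnn1-c1ccccc1 | intermediate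
19 | geranyl bromide | CC(C)=CCC/C(C)=C/CBr | starting material
20 | geranyltriphenylphosphonium bromide | CC(C)=CCC/C(C)=C/C[P+](c1ccccc1)(c1ccccc1)c1ccccc1.[Br-] | intermediate
21 | crocetindialdehyde (all-E) | O=C/C(C)=C/C=C/C(C)=C/C=C/C=C(C)/C=C/C=C(C)/C=O | starting material
22 | geranylidene(triphenyl)phosphorane | CC(C)=CCC/C(C)=C/C=P(c1ccccc1)(c1ccccc1)c1ccccc1 | intermediate (not isolated)
23 | apo-8'-lycopenal (all-E) | CC(C)=CCC/C(C)=C/C=C/C(C)=C/C=C/C(C)=C/C=C/C=C(C)/C=C/C=C(C)/C=O | intermediate
24 | potassium salt of 18 deprotonated at the CH2 next to sulfur | O=S(=O)([CH-][C@@H]1[C@H](C(C)(C)O[Si](CC)(CC)CC)CC[C@@]1(C)O[Si](CC)(CC)CC)c1nnnn1-c1ccccc1.[K+] | intermediate (not isolated)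
25 | bis(triethylsilyl) ether of the target (both tertiary hydroxyls silylated) | CC(C)=CCC/C(C)=C/C=C/C(C)=C/C=C/C(C)=C/C=C/C=C(C)/C=C/C=C(C)/C=C/[C@@H]1[C@H](C(C)(C)O[Si](CC)(CC)CC)CC[C@@]1(C)O[Si](CC)(CC)CC | intermediate
26 | (all-E)-2,6-cyclolycopene-1,5-diol, carotenoid C2 R, C5 R, C6 R | CC(C)=CCC/C(C)=C/C=C/C(C)=C/C=C/C(C)=C/C=C/C=C(C)/C=C/C=C(C)/C=C/[C@@H]1[C@H](C(C)(C)O)CC[C@@]1(C)O | target

**Summary**

Total step count: 16. Longest linear sequence: 14 steps (steps 1–12, 15, 16).

Steps most likely to fail: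

Step 5. After the conjugate addition the basic ylide may take a ketone α-hydrogen (at C6 or the methyl) faster than it closes on the carbonyl, which would stall ring closure, erode the C6 configuration or expel the silyloxy group. The fallback sets out from 6 and returns at 10, making the two ring bonds in separate steps without a basic ylide. C-allylation of 6 (NaH, allyl bromide, THF, 0 °C) should give the allyl keto malonate F1. Lombardo–Takai methylenation of the ketone (Zn, CH2Br2, TiCl4, THF/CH2Cl2, 0 °C) should give the isopropenyl diene F2. Ring-closing metathesis (second-generation Grubbs catalyst RuCl2(H2IMes)(PCy3)(=CHPh), CH2Cl2, 40 °C) should then close C4=C5 and give 10.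

Step 8. Capture of the planar tertiary C5 radical by oxygen may show poor facial selectivity, or the radical may be reduced instead of oxygenated. The fallback sets out from 13 and returns at 15, bypassing 14, and uses concerted peracid delivery. Epoxidation on the convex face (mCPBA, NaHCO3, CH2Cl2, 0 °C) should give the exo-epoxy lactone F3. Double methyl addition to the lactone (MeLi, THF, −78 °C) should give the epoxy diol F4. Hydride opening at the less substituted C4 (LiAlH4, THF, 0 °C → reflux) should then give triol 15.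

Step 15. Addition of the crowded sulfonyl carbanion to the α-branched polyenal may be slow, with self-condensation of the sulfone or low conversion. The fallback reverses the polarity of the C7=C8 olefination; it sets out from 15 and 23 and returns at 25. Persilylation of 15 (Et3SiOTf, 2,6-lutidine, CH2Cl2) should give the tris(triethylsilyl) ether F5. Direct Swern oxidation of its primary silyl ether (oxalyl chloride, DMSO, then i-Pr2NEt, −78 → −40 °C) should give the bis-silylated ring aldehyde F6. In parallel, reduction of 23 (NaBH4, MeOH/CH2Cl2, 0 °C) should give apo-8'-lycopenol F7, and PPh3·HBr (MeOH/CH2Cl2, rt) should convert it into the C30 phosphonium bromide F8. Wittig reaction of F8 with F6 (NaOMe, CH2Cl2/MeOH, 0 °C; then I2 cat.) should give 25; the weakly basic polyenyl ylide is chosen to limit epimerisation of F6 at C6.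

Further compounds
F1 | step 5 | dimethyl 2-allyl-2-[(2S)-1-[(tert-butyldiphenylsilyl)oxy]-3-oxobutan-2-yl]malonate | CC(=O)[C@H](CO[Si](c1ccccc1)(c1ccccc1)C(C)(C)C)C(CC=C)(C(=O)OC)C(=O)OC
F2 | step 5 | dimethyl 2-allyl-2-[(2S)-1-[(tert-butyldiphenylsilyl)oxy]-3-methylbut-3-en-2-yl]malonate | CC(=C)[C@H](CO[Si](c1ccccc1)(c1ccccc1)C(C)(C)C)C(CC=C)(C(=O)OC)C(=O)OC
F3 | step 8 | 4,5-epoxide of 13, oxirane oxygen cis to the ring-fusion hydrogens (exo) | O=C1OC[C@@H]2[C@H]1C[C@H]3O[C@@]23C
F4 | step 8 | epoxy diol from F3: ring carrying CH2OH and CMe2OH cis, oxirane on the opposite face | OC[C@@H]1[C@H](C(C)(C)O)C[C@H]2O[C@@]12C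
F5 | step 15 | tris(triethylsilyl) ether of 15 | CC[Si](CC)(CC)OC[C@@H]1[C@H](C(C)(C)O[Si](CC)(CC)CC)CC[C@@]1(C)O[Si](CC)(CC)CC
F6 | step 15 | (1R,2R,5R)-2-methyl-2-[(triethylsilyl)oxy]-5-{2-[(triethylsilyl)oxy]propan-2-yl}cyclopentane-1-carbaldehyde | O=C[C@@H]1[C@H](C(C)(C)O[Si](CC)(CC)CC)CC[C@@]1(C)O[Si](CC)(CC)CC
F7 | step 15 | apo-8'-lycopenol (all-E) | CC(C)=CCC/C(C)=C/C=C/C(C)=C/C=C/C(C)=C/C=C/C=C(C)/C=C/C=C(C)/CO
F8 | step 15 | apo-8'-lycopenyl(triphenyl)phosphonium bromide (all-E) | CC(C)=CCC/C(C)=C/C=C/C(C)=C/C=C/C(C)=C/C=C/C=C(C)/C=C/C=C(C)/C[P+](c1ccccc1)(c1ccccc1)c1ccccc1.[Br-]
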